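Both 1,4-benzodioxane rings share one feature: the oxygen on the benzylic, aryl-bearing carbon (O7' in the dioxane fused to ring A, the arene with the propenol chain; O7'' in the dioxane fused to ring B, the middle arene) is bonded to the arene carbon (C3 of ring A, C3' of ring B) ortho to the other ring oxygen. Cutting these aryl C–O bonds gives, twice, a 2-bromoaryl ether of a threo-1-arylpropane-1,3-diol, each made by an Evans glycolate syn-aldol. The key step is a twofold palladium-catalysed intramolecular C–O coupling of the dibromo diol that closes both dioxane rings in one operation, forming O7''–C3' with retention at all four stereocenters.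

Key step: step 9

Remark on labels: ring A carries the three-carbon chain at C1, the oxygen to C8' at C4 and Br (later O7') at C3. Ring B is bonded to C7' at C1', carries the oxygen to C8'' at C4' and Br (later O7'') at C3'. Ring C is the catechol ring, bonded to C7''. C9' and C9'' are the CH2O carbons on C8' and C8''.
Assumption: (4R)- and (4S)-4-benzyl-3-(chloroacetyl)oxazolidin-2-one are taken as purchasable; each is otherwise one N-acylation away from the parent oxazolidinone.

Step 1
Reactants: 1 3-bromo-4-hydroxybenzaldehyde; 2 methyl (triphenylphosphoranylidene)acetate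
Product: 3 methyl (E)-3-(3-bromo-4-hydroxyphenyl)prop-2-enoate
Conditions: toluene, 90 °C
Reagents that add atoms: none
Why: Wittig olefination with the ester-stabilised ylide should give the (E)-cinnamate and tolerates the free phenol and the aryl bromide.

Step 2
Reactants: 3 methyl (E)-3-(3-bromo-4-hydroxyphenyl)prop-2-enoate; 4 (4R)-4-benzyl-3-(chloroacetyl)oxazolidin-2-one
Product: 5 ring A glycolate imide (methyl (E)-3-(3-bromo-4-{2-[(4R)-4-benzyl-2-oxooxazolidin-3-yl]-2-oxoethoxy}phenyl)prop-2-enoate)
Conditions: K2CO3, NaI (cat.), MeCN, rt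
Reagents that add atoms: none
Why: Williamson ether synthesis (SN2 at the α-chloro imide with iodide catalysis) on the phenoxide should outpace attack at the imide carbonyls under the mild carbonate base, and the auxiliary stereocenter is not involved.

Step 3
Reactants: 1 3-bromo-4-hydroxybenzaldehyde; 6 (4S)-4-benzyl-3-(chloroacetyl)oxazolidin-2-one
Product: 7 ring B glycolate imide aldehyde ((4S)-4-benzyl-3-[(2-bromo-4-formylphenoxy)acetyl]oxazolidin-2-one)
Conditions: K2CO3, NaI (cat.), MeCN, rt
Reagents that add atoms: none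
Why: The same Williamson O-alkylation, run in a solvent that cannot condense with the aldehyde, should give the building block that carries both the later enolate site and the electrophilic formyl group of ring B.

Step 4
Reactants: 5 ring A glycolate imide; 7 ring B glycolate imide aldehyde
Product: 9 first syn-aldol adduct (C8' R and C7' S; free C7' hydroxyl; both imides intact), via dibutylboron (Z)-enolate 8 (not isolated)
Conditions: 5 (1.2 equiv), Bu2BOTf (1.15 equiv), iPr2NEt (1.3 equiv), CH2Cl2, −78 to 0 °C; then 7 (1.0 equiv), −78 to 0 °C; then pH 7 buffer, MeOH, 30% H2O2, 0 °C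
Reagents that add atoms: none
Why: Evans glycolate syn-aldol reaction, in which enolate 8 adds to 7 through a Zimmerman–Traxler chair on the face opposite the benzyl group of the (R)-auxiliary, which should set C8' (R at this stage) and C7' (S) syn, the slight excess of 5 over Bu2BOTf leaving no boron triflate to enolise the imide of 7.

Step 5
Reactants: 10 3,4-dihydroxybenzaldehyde
Product: 11 3,4-bis(triisopropylsilyloxy)benzaldehyde
Conditions: TIPSCl (2.4 equiv), imidazole, DMAP (cat.), DMF, 40 °C
Reagents that add atoms: triisopropylsilyl chloride (TIPSCl), CC(C)[Si](Cl)(C(C)C)C(C)C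
Why: Silyl ether formation on both phenols; TIPS is chosen because it should survive borohydride, phosphate base at 80 °C and iBu2AlH, yet leave with fluoride at the end.

Step 6
Reactants: 9 first syn-aldol adduct; 11 3,4-bis(triisopropylsilyloxy)benzaldehyde
Product: 13 bis-aldol adduct (C8' R and C7' S; C8'' S and C7'' R; two free benzylic hydroxyls), via O-boryl boron enolate 12 (not isolated)
Conditions: Bu2BOTf (2.3 equiv), iPr2NEt (2.6 equiv), CH2Cl2, −78 to 0 °C; then 11 (1.3 equiv), −78 to 0 °C; then pH 7 buffer, MeOH, 30% H2O2, 0 °C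
Reagents that add atoms: none
Why: Second Evans glycolate syn-aldol reaction, in which the first equivalent of Bu2BOTf masks the C7' hydroxyl as its borinate, the second forms the (Z)-enolate of the ring B glycolate, and the (S)-auxiliary should direct addition to 11 to set C8'' (S at this stage) and C7'' (R) syn under reagent control.

Step 7
Reactants: 13 bis-aldol adduct
Product: 14 tetraol (methyl (E)-3-{3-bromo-4-[((1S,2S)-1-{3-bromo-4-[((1R,2R)-1-[3,4-bis(triisopropylsilyloxy)phenyl]-1,3-dihydroxypropan-2-yl)oxy]phenyl}-1,3-dihydroxypropan-2-yl)oxy]phenyl}prop-2-enoate)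
Conditions: NaBH4 (excess), THF/H2O, 0 °C to rt
Reagents that add atoms: none
Why: Reductive removal of the auxiliaries (borohydride reduction of N-acyloxazolidinones in wet THF) should convert both activated imides into primary alcohols while the less electrophilic conjugated methyl ester is left alone; no bond to a stereocenter is broken, and C8' and C8'' change descriptor only through CIP priority.

Step 8
Reactants: 14 tetraol
Product: 15 dibromo diol (14 with O9' and O9'' as tert-butyldimethylsilyl ethers; C7' and C7'' hydroxyls free)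
Conditions: TBSCl (2.2 equiv), imidazole, CH2Cl2, 0 °C
Reagents that add atoms: tert-butyldimethylsilyl chloride (TBSCl), CC(C)(C)[Si](C)(C)Cl
Why: Sterically controlled silyl ether formation should select the two primary hydroxyls over the two hindered secondary benzylic ones, which must stay free for the ring closures.

Step 9
Reactants: 15 dibromo diol
Product: 17 bis(benzodioxane) ester (methyl (E)-3-[(2S,3S)-3-{(2R,3R)-3-[3,4-bis(triisopropylsilyloxy)phenyl]-2-(tert-butyldimethylsilyloxymethyl)-2,3-dihydro-1,4-benzodioxin-6-yl}-2-(tert-butyldimethylsilyloxymethyl)-2,3-dihydro-1,4-benzodioxin-6-yl]prop-2-enoate), via mono-cyclised bromo alcohol 16 (not isolated)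
Conditions: Pd(OAc)2 (10 mol%), 2-(di-tert-butylphosphino)-1,1'-binaphthyl (15 mol%), K3PO4, toluene, 80 °C
Reagents that add atoms: none
Why: Zerovalent palladium inserts into each aryl C–Br bond, the neighbouring secondary benzylic hydroxyl is deprotonated onto palladium to give a seven-membered aryl(alkoxo)palladacycle, and C–O reductive elimination releases the 1,4-dioxane ring; the bromide on the acrylate-bearing ring A is expected to react first (16), and the second turnover forms the O7''–C3' bond. The closest known reaction is the Buchwald–Hartwig intramolecular etherification of 2-(2-bromophenoxy)ethanols to 1,4-benzodioxanes. Each ring closes in a six-membered mode by delivery of an alkoxide oxygen to an arene carbon (formally 6-exo), the tether being the aryl ether O–C8–C7 chain already in place. No stereocenter is made: no bond to C7', C8', C7'' or C8'' is broken, so the two threo units set by the auxiliaries are carried with retention into the two trans-2,3-disubstituted rings. The step needs reductive elimination to outrun β-hydride elimination and needs the benzylic hydroxyls alone to react: the bulky electron-rich binaphthyl phosphine accelerates reductive elimination, the primary hydroxyls are silylated, and each hydroxyl can reach only its own bromide through a six-membered ring.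

Step 10
Reactants: 17 bis(benzodioxane) ester
Product: 18 silyl-protected allylic alcohol ((E)-prop-2-en-1-ol corresponding to 17)
Conditions: iBu2AlH (DIBAL-H, 3 equiv), CH2Cl2, −78 °C; aqueous potassium sodium tartrate
Reagents that add atoms: none
Why: 1,2-Reduction of the α,β-unsaturated ester with iBu2AlH at low temperature should give the (E)-allylic alcohol without touching silyl ethers, aryl ethers or stereocenters.

Step 11
Reactants: 18 silyl-protected allylic alcohol
Product: 19 target ((E)-3-[(2S,3S)-3-{(2R,3R)-3-(3,4-dihydroxyphenyl)-2-(hydroxymethyl)-2,3-dihydro-1,4-benzodioxin-6-yl}-2-(hydroxymethyl)-2,3-dihydro-1,4-benzodioxin-6-yl]prop-2-en-1-ol)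
Conditions: Bu4NF, AcOH, THF, 0 °C to rt, under argon
Reagents that add atoms: none
Why: Fluoride-mediated desilylation, driven by Si–F bond formation, should remove the two primary TBS and the two aryl TIPS ethers in one operation, the acetic acid buffer protecting the liberated catechol and the cinnamyl alcohol from base.

Compound list
1 | 3-bromo-4-hydroxybenzaldehyde | O=Cc1ccc(O)c(Br)c1 | starting material
2 | methyl (triphenylphosphoranylidene)acetate | COC(=O)C=P(c1ccccc1)(c1ccccc1)c1ccccc1 | starting material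
3 | methyl (E)-3-(3-bromo-4-hydroxyphenyl)prop-2-enoate | COC(=O)/C=C/c1ccc(O)c(Br)c1 | intermediate
4 | (4R)-4-benzyl-3-(chloroacetyl)oxazolidin-2-one | O=C(CCl)N1[C@H](Cc2ccccc2)COC1=O | starting material
5 | ring A glycolate imide, methyl (E)-3-(3-bromo-4-{2-[(4R)-4-benzyl-2-oxooxazolidin-3-yl]-2-oxoethoxy}phenyl)prop-2-enoate | COC(=O)/C=C/c1ccc(OCC(=O)N2[C@H](Cc3ccccc3)COC2=O)c(Br)c1 | intermediate
6 | (4S)-4-benzyl-3-(chloroacetyl)oxazolidin-2-one | O=C(CCl)N1[C@@H](Cc2ccccc2)COC1=O | starting material
7 | ring B glycolate imide aldehyde, (4S)-4-benzyl-3-[(2-bromo-4-formylphenoxy)acetyl]oxazolidin-2-one | O=Cc1ccc(OCC(=O)N2[C@@H](Cc3ccccc3)COC2=O)c(Br)c1 | intermediate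
8 | (Z)-dibutylboron enolate of 5 (aryloxy group cis to the boryloxy group) | COC(=O)/C=C/c1ccc(O/C=C(\OB(CCCC)CCCC)N2[C@H](Cc3ccccc3)COC2=O)c(Br)c1 | intermediate (not isolated)
9 | first syn-aldol adduct, (4R)-4-benzyl-3-[(2R,3S)-2-{2-bromo-4-[(E)-3-methoxy-3-oxoprop-1-enyl]phenoxy}-3-(3-bromo-4-{2-[(4S)-4-benzyl-2-oxooxazolidin-3-yl]-2-oxoethoxy}phenyl)-3-hydroxypropanoyl]oxazolidin-2-one | COC(=O)/C=C/c1ccc(O[C@H]([C@@H](O)c2ccc(OCC(=O)N3[C@@H](Cc4ccccc4)COC3=O)c(Br)c2)C(=O)N2[C@H](Cc3ccccc3)COC2=O)c(Br)c1 | intermediate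
10 | 3,4-dihydroxybenzaldehyde | O=Cc1ccc(O)c(O)c1 | starting material
11 | 3,4-bis(triisopropylsilyloxy)benzaldehyde | O=Cc1ccc(O[Si](C(C)C)(C(C)C)C(C)C)c(O[Si](C(C)C)(C(C)C)C(C)C)c1 | intermediate
12 | C7'-O-dibutylboryl (Z)-dibutylboron enolate of 9 (enolate at the ring B glycolate) | COC(=O)/C=C/c1ccc(O[C@H]([C@@H](OB(CCCC)CCCC)c2ccc(O/C=C(\OB(CCCC)CCCC)N3[C@@H](Cc4ccccc4)COC3=O)c(Br)c2)C(=O)N2[C@H](Cc3ccccc3)COC2=O)c(Br)c1 | intermediate (not isolated)
13 | bis-aldol adduct: 9 in which the ring B glycolate has become the (2S,3R)-2-aryloxy-3-[3,4-bis(triisopropylsilyloxy)phenyl]-3-hydroxypropanoyl imide of the (4S)-auxiliary | COC(=O)/C=C/c1ccc(O[C@H]([C@@H](O)c2ccc(O[C@@H]([C@H](O)c3ccc(O[Si](C(C)C)(C(C)C)C(C)C)c(O[Si](C(C)C)(C(C)C)C(C)C)c3)C(=O)N3[C@@H](Cc4ccccc4)COC3=O)c(Br)c2)C(=O)N2[C@H](Cc3ccccc3)COC2=O)c(Br)c1 | intermediate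
14 | tetraol, methyl (E)-3-{3-bromo-4-[((1S,2S)-1-{3-bromo-4-[((1R,2R)-1-[3,4-bis(triisopropylsilyloxy)phenyl]-1,3-dihydroxypropan-2-yl)oxy]phenyl}-1,3-dihydroxypropan-2-yl)oxy]phenyl}prop-2-enoate | COC(=O)/C=C/c1ccc(O[C@H]([C@@H](O)c2ccc(O[C@@H]([C@H](O)c3ccc(O[Si](C(C)C)(C(C)C)C(C)C)c(O[Si](C(C)C)(C(C)C)C(C)C)c3)CO)c(Br)c2)CO)c(Br)c1 | intermediate
15 | dibromo diol: 14 with both primary hydroxyls (O9', O9'') as tert-butyldimethylsilyl ethers, C7' (S) and C7'' (R) hydroxyls free | COC(=O)/C=C/c1ccc(O[C@H]([C@@H](O)c2ccc(O[C@@H]([C@H](O)c3ccc(O[Si](C(C)C)(C(C)C)C(C)C)c(O[Si](C(C)C)(C(C)C)C(C)C)c3)CO[Si](C)(C)C(C)(C)C)c(Br)c2)CO[Si](C)(C)C(C)(C)C)c(Br)c1 | intermediate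
16 | mono-cyclised bromo alcohol: (2S,3S)-benzodioxane fused to ring A closed, ring B still carrying Br at C3' and the open (1R,2R) unit with free C7'' hydroxyl | COC(=O)/C=C/c1ccc2c(c1)O[C@@H](c1ccc(O[C@@H]([C@H](O)c3ccc(O[Si](C(C)C)(C(C)C)C(C)C)c(O[Si](C(C)C)(C(C)C)C(C)C)c3)CO[Si](C)(C)C(C)(C)C)c(Br)c1)[C@H](CO[Si](C)(C)C(C)(C)C)O2 | intermediate (not isolated)
17 | bis(benzodioxane) ester, methyl (E)-3-[(2S,3S)-3-{(2R,3R)-3-[3,4-bis(triisopropylsilyloxy)phenyl]-2-(tert-butyldimethylsilyloxymethyl)-2,3-dihydro-1,4-benzodioxin-6-yl}-2-(tert-butyldimethylsilyloxymethyl)-2,3-dihydro-1,4-benzodioxin-6-yl]prop-2-enoate | COC(=O)/C=C/c1ccc2c(c1)O[C@@H](c1ccc3c(c1)O[C@H](c1ccc(O[Si](C(C)C)(C(C)C)C(C)C)c(O[Si](C(C)C)(C(C)C)C(C)C)c1)[C@@H](CO[Si](C)(C)C(C)(C)C)O3)[C@H](CO[Si](C)(C)C(C)(C)C)O2 | intermediate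
18 | silyl-protected allylic alcohol, the (E)-prop-2-en-1-ol corresponding to ester 17 | OC/C=C/c1ccc2c(c1)O[C@@H](c1ccc3c(c1)O[C@H](c1ccc(O[Si](C(C)C)(C(C)C)C(C)C)c(O[Si](C(C)C)(C(C)C)C(C)C)c1)[C@@H](CO[Si](C)(C)C(C)(C)C)O3)[C@H](CO[Si](C)(C)C(C)(C)C)O2 | intermediate
19 | (E)-3-[(2S,3S)-3-{(2R,3R)-3-(3,4-dihydroxyphenyl)-2-(hydroxymethyl)-2,3-dihydro-1,4-benzodioxin-6-yl}-2-(hydroxymethyl)-2,3-dihydro-1,4-benzodioxin-6-yl]prop-2-en-1-ol | OC/C=C/c1ccc2c(c1)O[C@@H](c1ccc3c(c1)O[C@H](c1ccc(O)c(O)c1)[C@@H](CO)O3)[C@H](CO)O2 | target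

Total step count: 11 steps.
Longest linear sequence: 9 steps (steps 1, 2, 4, 6, 7, 8, 9, 10, 11, from 1 to 19).

Steps most likely to fail

Step 9. β-Hydride elimination in the aryl(alkoxo)palladium intermediates would oxidise a benzylic carbinol to a ketone and reduce the C–Br bond, or the reaction may stall after the first closure. The fallback sets out from 15 and reverses the polarity of the arene. Miyaura borylation of both aryl bromides (Pd(dppf)Cl2, bis(pinacolato)diboron, KOAc, dioxane, 80 °C; the weak base forms no alkoxide) should give the bis(pinacol boronate) F1. A twofold intramolecular Chan–Lam etherification (Cu(OAc)2, pyridine, 4 Å molecular sieves, CH2Cl2, air, rt) should then close both dioxane rings through aryl–copper intermediates that have no β-hydride pathway, again without touching the stereocenters. The fallback comes back to the route at 17.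

Step 6. The free C7' hydroxyl may consume boron triflate unproductively, enolisation of the ring B glycolate may stay incomplete, or the first aldol unit may suffer retro-aldol cleavage or epimerisation at C8' during the long enolisation. The fallback sets out from 9: the C7' hydroxyl is silylated (Et3SiCl, imidazole, CH2Cl2) to the triethylsilyl ether F2, the aldol with 11 is run under the standard conditions with one equivalent of Bu2BOTf to give the silylated bis-aldol adduct F3, and the triethylsilyl group is removed with pyridinium p-toluenesulfonate in MeOH. The fallback comes back at 13.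

Step 4. Residual boron triflate and amine may enolise the glycolate imide inside aldehyde 7, leading to self-condensation and low conversion to the cross-aldol product. The fallback sets out from 1 and postpones the installation of the second imide: the phenol of 1 is protected (TBSCl, imidazole, DMF) to give 3-bromo-4-(tert-butyldimethylsilyloxy)benzaldehyde F4, enolate 8 is added to F4 to give the silyl-protected aldol adduct F5, the phenol is released with Bu4NF/AcOH at 0 °C to give the phenolic aldol adduct F6, and only then is the phenol alkylated with chloroacetyl imide 6 (K2CO3, NaI, MeCN). The fallback comes back at 9.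

Further compounds
F1 | step 9 | bis(pinacol boronate): 15 with both bromines (C3 of ring A, C3' of ring B) replaced by 4,4,5,5-tetramethyl-1,3,2-dioxaborolan-2-yl | COC(=O)/C=C/c1ccc(O[C@H]([C@@H](O)c2ccc(O[C@@H]([C@H](O)c3ccc(O[Si](C(C)C)(C(C)C)C(C)C)c(O[Si](C(C)C)(C(C)C)C(C)C)c3)CO[Si](C)(C)C(C)(C)C)c(B3OC(C)(C)C(C)(C)O3)c2)CO[Si](C)(C)C(C)(C)C)c(B2OC(C)(C)C(C)(C)O2)c1
F2 | step 6 | C7'-O-triethylsilyl ether of 9 | COC(=O)/C=C/c1ccc(O[C@H]([C@@H](O[Si](CC)(CC)CC)c2ccc(OCC(=O)N3[C@@H](Cc4ccccc4)COC3=O)c(Br)c2)C(=O)N2[C@H](Cc3ccccc3)COC2=O)c(Br)c1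
F3 | step 6 | C7'-O-triethylsilyl ether of bis-aldol adduct 13 | COC(=O)/C=C/c1ccc(O[C@H]([C@@H](O[Si](CC)(CC)CC)c2ccc(O[C@@H]([C@H](O)c3ccc(O[Si](C(C)C)(C(C)C)C(C)C)c(O[Si](C(C)C)(C(C)C)C(C)C)c3)C(=O)N3[C@@H](Cc4ccccc4)COC3=O)c(Br)c2)C(=O)N2[C@H](Cc3ccccc3)COC2=O)c(Br)c1
F4 | step 4 | 3-bromo-4-(tert-butyldimethylsilyloxy)benzaldehyde | O=Cc1ccc(O[Si](C)(C)C(C)(C)C)c(Br)c1
F5 | step 4 | syn-aldol adduct of 8 and F4, (2R,3S), ring B phenol as TBS ether | COC(=O)/C=C/c1ccc(O[C@H]([C@@H](O)c2ccc(O[Si](C)(C)C(C)(C)C)c(Br)c2)C(=O)N2[C@H](Cc3ccccc3)COC2=O)c(Br)c1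
F6 | step 4 | phenolic aldol adduct, F5 with free ring B phenol | COC(=O)/C=C/c1ccc(O[C@H]([C@@H](O)c2ccc(O)c(Br)c2)C(=O)N2[C@H](Cc3ccccc3)COC2=O)c(Br)c1
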